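**Plan**

1. Cuts: the N–OH bond (made last); pyridone C3–C(=O) (3-lithiopyridine plus decalin aldehyde, then oxidation); pyridone C5–C(OH) (5-lithiopyridine plus a 4-alkoxycyclohexenone); and, in the decalin (numbered as 2-methyl-1,2,4a,5,6,7,8,8a-octahydronaphthalene-1-carbonyl), the bonds C2–C3 and C4a–C8a after formal removal of H2 from C2 and C4a.
2. Enabling feature: in the cyclohexene ring C1–C2–C3=C4–C4a–C8a the alkene lies between the sp3 centres C2 and C4a, so the ring is the 1,4-dihydro form of a C2=C3–C4=C4a diene, and C1 carries the carbonyl between C2 and C8a. C3–C4–C4a therefore maps onto an allylidenephosphorane (nucleophilic at both ends) and C8a–C1–C2 onto an alkylidene acetoacetate (electrophilic at its β-carbon and its acetyl carbon).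
3. Forward: an open-chain phosphonium salt gives the ylide; conjugate addition closes the cyclohexane ring (ring A) and an intramolecular Wittig reaction closes the diene ring (ring B) in the same flask; cis-1,4-hydrogenation of the diene then gives the cis-fused octalin.
4. Decalin stereocentres: C8a forms without face control and is resolved through the (−)-menthyl ester (diastereomer separation, step 7); H-2 and H-4a are delivered together on the face of H-8a; C1 is set by equilibration.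
5. Epoxydiol stereocentres: CBS reduction sets the alkoxy carbon (later inverted by a Mitsunobu reaction); the aryllithium adds anti to it (tertiary carbinol); a hydroxyl-directed epoxidation sets the epoxide.
6. Assembly: pyridine C5 first, then C3; fluoride removes every silicon-based group; N-hydroxylation of the silylated pyridone ends the route.

Key step: step 5

Assumption: 1,4-dioxaspiro[4.5]dec-6-en-8-one, 3-bromo-2,4-dichloropyridine and (−)-menthyl acetoacetate are bought; no facial bias is assumed in the conjugate addition of step 5, so the menthyl ester serves only as a resolving handle.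

**Route**

Step 1
Reactants: 1 hept-6-en-1-ol
Product: 2 hept-6-enal
Conditions: TEMPO (10 mol %), PhI(OAc)2, CH2Cl2, rt
Reagents that add atoms: none
Why: Nitroxyl-catalysed oxidation of a primary alcohol should stop at the aldehyde and leave the terminal alkene untouched.

Step 2
Reactants: 2 hept-6-enal
Product: 3 (6E)-8-bromooct-6-enal
Conditions: allyl bromide (4 equiv), second-generation Grubbs catalyst (H2IMes)(PCy3)Cl2Ru=CHPh (3 mol %), CH2Cl2, 40 °C
Reagents that add atoms: allyl bromide, C=CCBr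
Why: Olefin cross-metathesis of the terminal alkene with excess allyl bromide should give the allylic bromide with loss of ethene; the alkene geometry is erased in step 5.

Step 3
Reactants: 3 (6E)-8-bromooct-6-enal
Product: 4 [(2E)-8-oxooct-2-en-1-yl]triphenylphosphonium bromide
Conditions: PPh3, toluene, 50 °C
Reagents that add atoms: triphenylphosphine, c1ccc(cc1)P(c1ccccc1)c1ccccc1
Why: SN2 quaternisation of the primary allylic bromide should give the phosphonium salt, the aldehyde being inert to the phosphine.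

Step 4
Reactants: 4 [(2E)-8-oxooct-2-en-1-yl]triphenylphosphonium bromide; 5 (1R,2S,5R)-menthyl 3-oxobutanoate
Product: 6 [(2E)-9-{[(1R,2S,5R)-menthyl]oxycarbonyl}-10-oxoundeca-2,8-dien-1-yl]triphenylphosphonium bromide (either geometry at C8=C9)
Conditions: piperidine (10 mol %), AcOH (10 mol %), 4 Å molecular sieves, CH2Cl2, 0 °C
Reagents that add atoms: none
Why: Knoevenagel condensation of the aldehyde with the β-keto ester should give the alkylidene acetoacetate; the amine is too weak to deprotonate the phosphonium salt, and low temperature with one equivalent of 5 limits bis-addition.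

Step 5
Reactants: 6 [(2E)-9-{[(1R,2S,5R)-menthyl]oxycarbonyl}-10-oxoundeca-2,8-dien-1-yl]triphenylphosphonium bromide
Product: 10 (1R,2S,5R)-menthyl (8aS)-2-methyl-1,5,6,7,8,8a-hexahydronaphthalene-1-carboxylate, via allylidenephosphorane 7 (not isolated), via phosphonium enolate 8 (not isolated), via cyclohexylidene ylide 9 (not isolated)
Conditions: NaN(SiMe3)2 (1.0 equiv), THF (0.01 M), −78 °C → 65 °C
Reagents that add atoms: none
Why: The base removes the proton next to phosphorus to give ylide 7, whose γ-carbon adds to the β-carbon of the alkylidene acetoacetate (C4a–C8a) to give 8, a proton shift from the γ-CH to the enolate gives ylide 9, and its intramolecular Wittig reaction with the acetyl carbonyl forms C2=C3 and expels Ph3PO. The closest known reaction is the annulation of allylidenetriphenylphosphorane with alkylidene acetoacetates and enones to cyclohexa-1,3-dienes (tandem Michael addition–ylide olefination). Ring A closes by 6-exo-trig conjugate addition and ring B by a six-membered intramolecular Wittig olefination through an oxaphosphetane. C8a is the only new stereocentre that persists and forms without face control because the menthyl group is remote, so 10 should arise together with its 8aR diastereomer, while C1 is epimerisable and C4a is sp2. The step needs γ- over α-attack of the ylide and olefination of the ketone rather than the ester: the six- against eight-membered transition state secures the first and the higher electrophilicity of the methyl ketone the second. One equivalent of a non-nucleophilic base and high dilution should suppress migration of the diene into conjugation with the ester and intermolecular addition.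

Step 6
Reactants: 10 (1R,2S,5R)-menthyl (8aS)-2-methyl-1,5,6,7,8,8a-hexahydronaphthalene-1-carboxylate
Product: 11 (1R,2S,5R)-menthyl (2S,4aR,8aR)-2-methyl-1,2,4a,5,6,7,8,8a-octahydronaphthalene-1-carboxylate (both C1 epimers)
Conditions: (naphthalene)Cr(CO)3 (15 mol %), H2 (50 atm), acetone, 40 °C
Reagents that add atoms: none
Why: Arene-Cr(CO)3-catalysed 1,4-hydrogenation of the ring-locked s-cis diene should add both hydrogens to C2 and C4a from one face and leave C3=C4; the metal should bind the face of the axial H-8a (equatorial approach to C4a, away from the axial hydrogens at C6 and C8), which gives the cis ring fusion and the methyl group cis to C8.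

Step 7
Reactants: 11 (1R,2S,5R)-menthyl (2S,4aR,8aR)-2-methyl-1,2,4a,5,6,7,8,8a-octahydronaphthalene-1-carboxylate (both C1 epimers)
Product: 12 (1R,2S,5R)-menthyl (1R,2S,4aR,8aR)-2-methyl-1,2,4a,5,6,7,8,8a-octahydronaphthalene-1-carboxylate
Conditions: KOtBu (0.2 equiv), t-BuOH–THF, 40 °C; then chromatography on silica gel
Reagents that add atoms: none
Why: Alkoxide-catalysed epimerisation through the ester enolate should place the ester trans to both the C2 methyl and C8 (all three equatorial on ring B), and the two menthyl esters of antipodal bicycles are diastereomers that should separate on silica, which fixes the absolute configuration of the decalin.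

Step 8
Reactants: 12 (1R,2S,5R)-menthyl (1R,2S,4aR,8aR)-2-methyl-1,2,4a,5,6,7,8,8a-octahydronaphthalene-1-carboxylate
Product: 13 [(1R,2S,4aR,8aR)-2-methyl-1,2,4a,5,6,7,8,8a-octahydronaphthalen-1-yl]methanol
Conditions: LiAlH4, THF, 0 °C → 50 °C
Reagents that add atoms: none
Why: Hydride reduction of the ester should give the primary alcohol and release menthol without touching a stereocentre or the isolated alkene.

Step 9
Reactants: 13 [(1R,2S,4aR,8aR)-2-methyl-1,2,4a,5,6,7,8,8a-octahydronaphthalen-1-yl]methanol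
Product: 14 (1R,2S,4aR,8aR)-2-methyl-1,2,4a,5,6,7,8,8a-octahydronaphthalene-1-carbaldehyde
Conditions: Dess–Martin periodinane, CH2Cl2, 0 °C → rt
Reagents that add atoms: none
Why: Dess–Martin oxidation should give the α-branched aldehyde under near-neutral conditions, C1 being already in its preferred configuration.

Step 10
Reactants: 15 3-bromo-2,4-dichloropyridine
Product: 16 3-bromo-2,4-bis[2-(trimethylsilyl)ethoxy]pyridine
Conditions: Me3SiCH2CH2OH (2.5 equiv), NaH, DMF, 0 → 70 °C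
Reagents that add atoms: 2-(trimethylsilyl)ethanol, C[Si](C)(C)CCO
Why: Twofold nucleophilic aromatic substitution of the 2- and 4-chlorides, both activated by the ring nitrogen, should install two fluoride-labile ethers while the unactivated C3 bromide stays.

Step 11
Reactants: 16 3-bromo-2,4-bis[2-(trimethylsilyl)ethoxy]pyridine
Product: 17 3-bromo-5-iodo-2,4-bis[2-(trimethylsilyl)ethoxy]pyridine
Conditions: N-iodosuccinimide, CF3CO2H (10 mol %), MeCN, rt
Reagents that add atoms: N-iodosuccinimide, O=C1CCC(=O)N1I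
Why: Electrophilic aromatic iodination should occur at C5, the only free position ortho and para to the two alkoxy groups.

Step 12
Reactants: 18 1,4-dioxaspiro[4.5]dec-6-en-8-one
Product: 19 (8S)-1,4-dioxaspiro[4.5]dec-6-en-8-ol
Conditions: (R)-2-methyl-CBS-oxazaborolidine (10 mol %), BH3·SMe2, THF, −20 °C; MeOH quench
Reagents that add atoms: none
Why: Corey–Bakshi–Shibata reduction with the alkene branch as the large group should give the S allylic alcohol by the usual model, which sets the absolute configuration of the whole epoxydiol unit.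

Step 13
Reactants: 19 (8S)-1,4-dioxaspiro[4.5]dec-6-en-8-ol
Product: 20 (8S)-8-[(4-methoxybenzyl)oxy]-1,4-dioxaspiro[4.5]dec-6-ene
Conditions: NaH, 4-methoxybenzyl chloride, Bu4NI (cat.), THF–DMF, 0 °C → rt
Reagents that add atoms: 4-methoxybenzyl chloride, COc1ccc(CCl)cc1
Why: Williamson etherification should give an ether that survives organolithium reagents and is removable without fluoride or acid.

Step 14
Reactants: 20 (8S)-8-[(4-methoxybenzyl)oxy]-1,4-dioxaspiro[4.5]dec-6-ene
Product: 21 (4S)-4-[(4-methoxybenzyl)oxy]cyclohex-2-en-1-one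
Conditions: pyridinium p-toluenesulfonate (cat.), acetone–H2O, 50 °C
Reagents that add atoms: water, O
Why: Mild acid-catalysed ketal hydrolysis should free the enone without elimination of the γ-alkoxy group.

Step 15
Reactants: 17 3-bromo-5-iodo-2,4-bis[2-(trimethylsilyl)ethoxy]pyridine; 21 (4S)-4-[(4-methoxybenzyl)oxy]cyclohex-2-en-1-one
Product: 24 3-bromo-5-[(1R,4S)-4-[(4-methoxybenzyl)oxy]-1-(triethylsilyloxy)cyclohex-2-en-1-yl]-2,4-bis[2-(trimethylsilyl)ethoxy]pyridine, via aryllithium 22 (not isolated), via lithium alkoxide 23 (not isolated)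
Conditions: n-BuLi (1.05 equiv), THF, −78 °C; then 21, −78 °C; then Et3SiOTf, −78 → 0 °C
Reagents that add atoms: triethylsilyl trifluoromethanesulfonate, CC[Si](CC)(CC)OS(=O)(=O)C(F)(F)F
Why: Iodine–lithium exchange is faster than bromine–lithium exchange, and 1,2-addition of the aryllithium to the enone should occur anti to the C4 alkoxy group (setting the tertiary carbinol), the alkoxide being trapped as its silyl ether.

Step 16
Reactants: 24 3-bromo-5-[(1R,4S)-4-[(4-methoxybenzyl)oxy]-1-(triethylsilyloxy)cyclohex-2-en-1-yl]-2,4-bis[2-(trimethylsilyl)ethoxy]pyridine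
Product: 25 (1S,4R)-4-{5-bromo-4,6-bis[2-(trimethylsilyl)ethoxy]pyridin-3-yl}-4-(triethylsilyloxy)cyclohex-2-en-1-ol
Conditions: DDQ, CH2Cl2–pH 7 buffer, 0 °C
Reagents that add atoms: none
Why: Oxidative cleavage of the 4-methoxybenzyl ether under buffered conditions should free the allylic alcohol while the silyl ethers stay.

Step 17
Reactants: 25 (1S,4R)-4-{5-bromo-4,6-bis[2-(trimethylsilyl)ethoxy]pyridin-3-yl}-4-(triethylsilyloxy)cyclohex-2-en-1-ol
Product: 27 (1R,4R)-4-{5-bromo-4,6-bis[2-(trimethylsilyl)ethoxy]pyridin-3-yl}-4-(triethylsilyloxy)cyclohex-2-en-1-ol, via 4-nitrobenzoate 26 (not isolated)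
Conditions: PPh3, DIAD, 4-nitrobenzoic acid, THF, 0 °C → rt; then K2CO3 (0.2 equiv), MeOH, rt
Reagents that add atoms: 4-nitrobenzoic acid, OC(=O)c1ccc(cc1)[N+](=O)[O-]
Why: Mitsunobu reaction inverts the secondary allylic carbinol by SN2 displacement, and methanolysis of the ester should leave the hydroxyl cis to the pyridyl group.

Step 18
Reactants: 27 (1R,4R)-4-{5-bromo-4,6-bis[2-(trimethylsilyl)ethoxy]pyridin-3-yl}-4-(triethylsilyloxy)cyclohex-2-en-1-ol
Product: 28 (1R,2R,5S,6R)-5-{5-bromo-4,6-bis[2-(trimethylsilyl)ethoxy]pyridin-3-yl}-5-(triethylsilyloxy)-7-oxabicyclo[4.1.0]heptan-2-ol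
Conditions: VO(acac)2 (5 mol %), t-BuOOH, CH2Cl2, 0 °C → rt
Reagents that add atoms: tert-butyl hydroperoxide, CC(C)(C)OO
Why: Vanadium-catalysed hydroxyl-directed epoxidation should deliver oxygen syn to the free allylic hydroxyl and anti to the silylated tertiary oxygen, which sets both epoxide carbons.

Step 19
Reactants: 28 (1R,2R,5S,6R)-5-{5-bromo-4,6-bis[2-(trimethylsilyl)ethoxy]pyridin-3-yl}-5-(triethylsilyloxy)-7-oxabicyclo[4.1.0]heptan-2-ol
Product: 29 3-bromo-5-[(1R,2S,5R,6S)-2,5-bis(triethylsilyloxy)-7-oxabicyclo[4.1.0]heptan-2-yl]-2,4-bis[2-(trimethylsilyl)ethoxy]pyridine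
Conditions: Et3SiCl, imidazole, DMF, 0 °C → rt
Reagents that add atoms: chlorotriethylsilane, CC[Si](Cl)(CC)CC
Why: Silylation protects the secondary alcohol against the organolithium of step 20 and the oxidation of step 21.

Step 20
Reactants: 29 3-bromo-5-[(1R,2S,5R,6S)-2,5-bis(triethylsilyloxy)-7-oxabicyclo[4.1.0]heptan-2-yl]-2,4-bis[2-(trimethylsilyl)ethoxy]pyridine; 14 (1R,2S,4aR,8aR)-2-methyl-1,2,4a,5,6,7,8,8a-octahydronaphthalene-1-carbaldehyde
Product: 31 {5-[(1R,2S,5R,6S)-2,5-bis(triethylsilyloxy)-7-oxabicyclo[4.1.0]heptan-2-yl]-2,4-bis[2-(trimethylsilyl)ethoxy]pyridin-3-yl}[(1R,2S,4aR,8aR)-2-methyl-1,2,4a,5,6,7,8,8a-octahydronaphthalen-1-yl]methanol (either carbinol configuration), via aryllithium 30 (not isolated)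
Conditions: n-BuLi (1.05 equiv), THF, −78 °C; then 14, −78 → −40 °C
Reagents that add atoms: none
Why: Bromine–lithium exchange between the two alkoxy groups is fast at −78 °C, where the epoxide and silyl ethers are inert, and the aryllithium should add to the aldehyde; the new carbinol centre is removed in step 21.

Step 21
Reactants: 31 pyridyl decalinyl carbinol
Product: 32 {5-[(1R,2S,5R,6S)-2,5-bis(triethylsilyloxy)-7-oxabicyclo[4.1.0]heptan-2-yl]-2,4-bis[2-(trimethylsilyl)ethoxy]pyridin-3-yl}[(1R,2S,4aR,8aR)-2-methyl-1,2,4a,5,6,7,8,8a-octahydronaphthalen-1-yl]methanone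
Conditions: Dess–Martin periodinane, CH2Cl2, 0 °C → rt
Reagents that add atoms: none
Why: Dess–Martin oxidation of the hindered secondary carbinol should give the aryl ketone without affecting the alkene, epoxide or silyl ethers.

Step 22
Reactants: 32 protected aryl ketone
Product: 33 4-hydroxy-5-[(1R,2S,5R,6R)-2,5-dihydroxy-7-oxabicyclo[4.1.0]heptan-2-yl]-3-[(1R,2S,4aR,8aR)-2-methyl-1,2,4a,5,6,7,8,8a-octahydronaphthalene-1-carbonyl]pyridin-2(1H)-one
Conditions: Bu4NF (8 equiv), THF, 0 → 40 °C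
Reagents that add atoms: none
Why: Fluoride should cleave both triethylsilyl ethers and fragment both 2-(trimethylsilyl)ethyl ethers (loss of ethene) to the 4-hydroxy-2-pyridone, and C1 of the decalin already holds its thermodynamic configuration.

Step 23
Reactants: 33 N-unsubstituted pyridone
Product: 36 fischerin, via tetrakis(trimethylsilyl) derivative 34 (not isolated), via N-silyloxy pyridone 35 (not isolated)
Conditions: N,O-bis(trimethylsilyl)acetamide, CH2Cl2, rt; then MoO5·pyridine·HMPA (1.5 equiv), CH2Cl2, rt; aq. NaHCO3–MeOH work-up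
Reagents that add atoms: MoO5·pyridine·HMPA, O=[Mo]12(OO1)OO2.c1ccncc1.CN(C)P(=O)(N(C)C)N(C)C
Why: N-Hydroxylation of O-silylated 2-pyridones by a peroxomolybdenum reagent (oxygen transfer to the ring nitrogen of the 2-silyloxypyridine, then oxygen-to-oxygen silyl shift and hydrolysis) is known for 3-acyl-4-hydroxy-2-pyridones and should give the 1-hydroxy-2-pyridone.

**Compound list**

1 | hept-6-en-1-ol | OCCCCCC=C | starting material
2 | hept-6-enal | O=CCCCCC=C | intermediate
3 | (6E)-8-bromooct-6-enal | O=CCCCC/C=C/CBr | intermediate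
4 | [(2E)-8-oxooct-2-en-1-yl]triphenylphosphonium bromide | O=CCCCC/C=C/C[P+](c1ccccc1)(c1ccccc1)c1ccccc1.[Br-] | intermediate
5 | (1R,2S,5R)-menthyl 3-oxobutanoate | CC(=O)CC(=O)O[C@@H]1C[C@H](C)CC[C@H]1C(C)C | starting material
6 | [(2E)-9-{[(1R,2S,5R)-menthyl]oxycarbonyl}-10-oxoundeca-2,8-dien-1-yl]triphenylphosphonium bromide | CC(=O)C(=CCCCC/C=C/C[P+](c1ccccc1)(c1ccccc1)c1ccccc1)C(=O)O[C@@H]1C[C@H](C)CC[C@H]1C(C)C.[Br-] | intermediate
7 | (1R,2S,5R)-menthyl 2-acetyl-10-(triphenyl-λ5-phosphanylidene)deca-2,8-dienoate | CC(=O)C(=CCCCCC=CC=P(c1ccccc1)(c1ccccc1)c1ccccc1)C(=O)O[C@@H]1C[C@H](C)CC[C@H]1C(C)C | intermediate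
8 | zwitterion: enolate of (1R,2S,5R)-menthyl 3-oxo-2-{2-[2-(triphenylphosphonio)ethenyl]cyclohexyl}butanoate (ring carbon bearing the keto ester as in 10) | CC([O-])=C(C(=O)O[C@@H]1C[C@H](C)CC[C@H]1C(C)C)[C@@H]1CCCCC1C=C[P+](c1ccccc1)(c1ccccc1)c1ccccc1 | intermediate
9 | (1R,2S,5R)-menthyl 3-oxo-2-{2-[2-(triphenyl-λ5-phosphanylidene)ethylidene]cyclohexyl}butanoate | CC(=O)C(C(=O)O[C@@H]1C[C@H](C)CC[C@H]1C(C)C)[C@@H]1CCCCC1=CC=P(c1ccccc1)(c1ccccc1)c1ccccc1 | intermediate
10 | (1R,2S,5R)-menthyl (8aS)-2-methyl-1,5,6,7,8,8a-hexahydronaphthalene-1-carboxylate (C1 epimers; accompanied by its 8aR diastereomer until step 7) | CC1=CC=C2CCCC[C@H]2C1C(=O)O[C@@H]1C[C@H](C)CC[C@H]1C(C)C | intermediate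
11 | (1R,2S,5R)-menthyl (2S,4aR,8aR)-2-methyl-1,2,4a,5,6,7,8,8a-octahydronaphthalene-1-carboxylate (C1 epimers) | C[C@H]1C=C[C@H]2CCCC[C@H]2C1C(=O)O[C@@H]1C[C@H](C)CC[C@H]1C(C)C | intermediate
12 | (1R,2S,5R)-menthyl (1R,2S,4aR,8aR)-2-methyl-1,2,4a,5,6,7,8,8a-octahydronaphthalene-1-carboxylate | C[C@H]1C=C[C@H]2CCCC[C@H]2[C@@H]1C(=O)O[C@@H]1C[C@H](C)CC[C@H]1C(C)C | intermediate
13 | [(1R,2S,4aR,8aR)-2-methyl-1,2,4a,5,6,7,8,8a-octahydronaphthalen-1-yl]methanol | C[C@H]1C=C[C@H]2CCCC[C@H]2[C@@H]1CO | intermediate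
14 | (1R,2S,4aR,8aR)-2-methyl-1,2,4a,5,6,7,8,8a-octahydronaphthalene-1-carbaldehyde | C[C@H]1C=C[C@H]2CCCC[C@H]2[C@@H]1C=O | intermediate
15 | 3-bromo-2,4-dichloropyridine | Clc1nccc(Cl)c1Br | starting material
16 | 3-bromo-2,4-bis[2-(trimethylsilyl)ethoxy]pyridine | C[Si](C)(C)CCOc1nccc(OCC[Si](C)(C)C)c1Br | intermediate
17 | 3-bromo-5-iodo-2,4-bis[2-(trimethylsilyl)ethoxy]pyridine | C[Si](C)(C)CCOc1ncc(I)c(OCC[Si](C)(C)C)c1Br | intermediate
18 | 1,4-dioxaspiro[4.5]dec-6-en-8-one | O=C1CCC2(OCCO2)C=C1 | starting material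
19 | (8S)-1,4-dioxaspiro[4.5]dec-6-en-8-ol | O[C@H]1CCC2(OCCO2)C=C1 | intermediate
20 | (8S)-8-[(4-methoxybenzyl)oxy]-1,4-dioxaspiro[4.5]dec-6-ene | COc1ccc(CO[C@H]2CCC3(OCCO3)C=C2)cc1 | intermediate
21 | (4S)-4-[(4-methoxybenzyl)oxy]cyclohex-2-en-1-one | O=C1CC[C@H](OCc2ccc(OC)cc2)C=C1 | intermediate
22 | {5-bromo-4,6-bis[2-(trimethylsilyl)ethoxy]pyridin-3-yl}lithium | C[Si](C)(C)CCOc1ncc([Li])c(OCC[Si](C)(C)C)c1Br | intermediate
23 | lithium (1R,4S)-1-{5-bromo-4,6-bis[2-(trimethylsilyl)ethoxy]pyridin-3-yl}-4-[(4-methoxybenzyl)oxy]cyclohex-2-en-1-olate | C[Si](C)(C)CCOc1ncc(c(OCC[Si](C)(C)C)c1Br)[C@@]1(O[Li])CC[C@H](OCc2ccc(OC)cc2)C=C1 | intermediate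
24 | 3-bromo-5-[(1R,4S)-4-[(4-methoxybenzyl)oxy]-1-(triethylsilyloxy)cyclohex-2-en-1-yl]-2,4-bis[2-(trimethylsilyl)ethoxy]pyridine | C[Si](C)(C)CCOc1ncc(c(OCC[Si](C)(C)C)c1Br)[C@@]1(O[Si](CC)(CC)CC)CC[C@H](OCc2ccc(OC)cc2)C=C1 | intermediate
25 | (1S,4R)-4-{5-bromo-4,6-bis[2-(trimethylsilyl)ethoxy]pyridin-3-yl}-4-(triethylsilyloxy)cyclohex-2-en-1-ol | C[Si](C)(C)CCOc1ncc(c(OCC[Si](C)(C)C)c1Br)[C@@]1(O[Si](CC)(CC)CC)CC[C@H](O)C=C1 | intermediate
26 | (1R,4R)-4-{5-bromo-4,6-bis[2-(trimethylsilyl)ethoxy]pyridin-3-yl}-4-(triethylsilyloxy)cyclohex-2-en-1-yl 4-nitrobenzoate | C[Si](C)(C)CCOc1ncc(c(OCC[Si](C)(C)C)c1Br)[C@@]1(O[Si](CC)(CC)CC)CC[C@@H](OC(=O)c2ccc(cc2)[N+](=O)[O-])C=C1 | intermediate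
27 | (1R,4R)-4-{5-bromo-4,6-bis[2-(trimethylsilyl)ethoxy]pyridin-3-yl}-4-(triethylsilyloxy)cyclohex-2-en-1-ol | C[Si](C)(C)CCOc1ncc(c(OCC[Si](C)(C)C)c1Br)[C@@]1(O[Si](CC)(CC)CC)CC[C@@H](O)C=C1 | intermediate
28 | (1R,2R,5S,6R)-5-{5-bromo-4,6-bis[2-(trimethylsilyl)ethoxy]pyridin-3-yl}-5-(triethylsilyloxy)-7-oxabicyclo[4.1.0]heptan-2-ol | C[Si](C)(C)CCOc1ncc(c(OCC[Si](C)(C)C)c1Br)[C@@]1(O[Si](CC)(CC)CC)CC[C@@H](O)[C@H]2O[C@H]21 | intermediate
29 | 3-bromo-5-[(1R,2S,5R,6S)-2,5-bis(triethylsilyloxy)-7-oxabicyclo[4.1.0]heptan-2-yl]-2,4-bis[2-(trimethylsilyl)ethoxy]pyridine | C[Si](C)(C)CCOc1ncc(c(OCC[Si](C)(C)C)c1Br)[C@@]1(O[Si](CC)(CC)CC)CC[C@@H](O[Si](CC)(CC)CC)[C@H]2O[C@H]21 | intermediate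
30 | {5-[(1R,2S,5R,6S)-2,5-bis(triethylsilyloxy)-7-oxabicyclo[4.1.0]heptan-2-yl]-2,4-bis[2-(trimethylsilyl)ethoxy]pyridin-3-yl}lithium | C[Si](C)(C)CCOc1ncc(c(OCC[Si](C)(C)C)c1[Li])[C@@]1(O[Si](CC)(CC)CC)CC[C@@H](O[Si](CC)(CC)CC)[C@H]2O[C@H]21 | intermediate
31 | {5-[(1R,2S,5R,6S)-2,5-bis(triethylsilyloxy)-7-oxabicyclo[4.1.0]heptan-2-yl]-2,4-bis[2-(trimethylsilyl)ethoxy]pyridin-3-yl}[(1R,2S,4aR,8aR)-2-methyl-1,2,4a,5,6,7,8,8a-octahydronaphthalen-1-yl]methanol (carbinol epimers) | C[C@H]1C=C[C@H]2CCCC[C@H]2[C@@H]1C(O)c1c(OCC[Si](C)(C)C)c([C@@]2(O[Si](CC)(CC)CC)CC[C@@H](O[Si](CC)(CC)CC)[C@H]3O[C@H]32)cnc1OCC[Si](C)(C)C | intermediate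
32 | {5-[(1R,2S,5R,6S)-2,5-bis(triethylsilyloxy)-7-oxabicyclo[4.1.0]heptan-2-yl]-2,4-bis[2-(trimethylsilyl)ethoxy]pyridin-3-yl}[(1R,2S,4aR,8aR)-2-methyl-1,2,4a,5,6,7,8,8a-octahydronaphthalen-1-yl]methanone | C[C@H]1C=C[C@H]2CCCC[C@H]2[C@@H]1C(=O)c1c(OCC[Si](C)(C)C)c([C@@]2(O[Si](CC)(CC)CC)CC[C@@H](O[Si](CC)(CC)CC)[C@H]3O[C@H]32)cnc1OCC[Si](C)(C)C | intermediate
33 | 4-hydroxy-5-[(1R,2S,5R,6R)-2,5-dihydroxy-7-oxabicyclo[4.1.0]heptan-2-yl]-3-[(1R,2S,4aR,8aR)-2-methyl-1,2,4a,5,6,7,8,8a-octahydronaphthalene-1-carbonyl]pyridin-2(1H)-one | C[C@H]1C=C[C@H]2CCCC[C@H]2[C@@H]1C(=O)c1c(O)c([C@@]2(O)CC[C@@H](O)[C@H]3O[C@H]32)c[nH]c1=O | intermediate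
34 | tetrakis(trimethylsilyl) derivative of 33 (2,4-bis(trimethylsilyloxy)pyridine, both alcohols as trimethylsilyl ethers) | C[C@H]1C=C[C@H]2CCCC[C@H]2[C@@H]1C(=O)c1c(O[Si](C)(C)C)c([C@@]2(O[Si](C)(C)C)CC[C@@H](O[Si](C)(C)C)[C@H]3O[C@H]32)cnc1O[Si](C)(C)C | intermediate
35 | 1,4-bis(trimethylsilyloxy)pyridin-2(1H)-one form of fischerin, both alcohols as trimethylsilyl ethers | C[C@H]1C=C[C@H]2CCCC[C@H]2[C@@H]1C(=O)c1c(O[Si](C)(C)C)c([C@@]2(O[Si](C)(C)C)CC[C@@H](O[Si](C)(C)C)[C@H]3O[C@H]32)cn(O[Si](C)(C)C)c1=O | intermediate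
36 | fischerin: 1,4-dihydroxy-5-[(1R,2S,5R,6R)-2,5-dihydroxy-7-oxabicyclo[4.1.0]heptan-2-yl]-3-[(1R,2S,4aR,8aR)-2-methyl-1,2,4a,5,6,7,8,8a-octahydronaphthalene-1-carbonyl]pyridin-2(1H)-one | C[C@H]1C=C[C@H]2CCCC[C@H]2[C@@H]1C(=O)c1c(O)c([C@@]2(O)CC[C@@H](O)[C@H]3O[C@H]32)cn(O)c1=O | target

**Totals**

Total step count: 23. Longest linear sequence: 13 steps (steps 1–9, then 20–23).

**Steps most likely to fail**

Step 5 (annulation). What may go wrong: intermolecular conjugate addition in place of ring closure, a Wittig closure that stalls because the β-keto ester stays as its enolate, and base-induced migration of the diene into conjugation with the ester. Fallback, from 2 back to 10, a stepwise Lewis-acid route: cross-metathesis of 2 with allyltrimethylsilane (second-generation Grubbs catalyst) should give (6E)-8-(trimethylsilyl)oct-6-enal F1. Knoevenagel condensation with 5 gives (1R,2S,5R)-menthyl 2-acetyl-10-(trimethylsilyl)deca-2,8-dienoate F2. TiCl4 at −78 °C triggers the intramolecular Hosomi–Sakurai conjugate addition to (1R,2S,5R)-menthyl 2-(2-ethenylcyclohexyl)-3-oxobutanoate F3 (C4a–C8a bond). Me2AlCl then promotes the intramolecular carbonyl-ene reaction of the vinyl group with the chelated ketone to (1R,2S,5R)-menthyl (8aS)-2-hydroxy-2-methyl-1,2,3,5,6,7,8,8a-octahydronaphthalene-1-carboxylate F4 (C2–C3 bond). Dehydration with Burgess reagent gives diene 10.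

Step 6 (1,4-hydrogenation). What may go wrong: hydrogen delivery from the wrong face of the diene, slow addition to the two fully substituted diene termini, and hydrogen shifts that move the diene before it is reduced. Fallback, from 2 back to 12, by Diels–Alder chemistry: Horner–Wadsworth–Emmons reaction of 2 with (1R,2S,5R)-menthyl (diethoxyphosphoryl)acetate and NaH gives (1R,2S,5R)-menthyl (2E)-nona-2,8-dienoate F5. Selective ozonolysis of the terminal alkene (O3, then PPh3) gives (1R,2S,5R)-menthyl (2E)-8-oxooct-2-enoate F6. Wittig reaction with the ylide of (E)-but-2-enyl(triphenyl)phosphonium bromide, followed by iodine-catalysed isomerisation, gives (1R,2S,5R)-menthyl (2E,8E,10E)-dodeca-2,8,10-trienoate F7. Thermal intramolecular Diels–Alder reaction (toluene, 150 °C) should give the cis-fused adduct through the exo transition state; chromatography removes the trans-fused isomer and the diastereomer of antipodal bicycle and leaves 12.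

Step 23 (N-hydroxylation). What may go wrong: incomplete oxygen transfer to the hindered ring nitrogen, competing epoxidation of the C3=C4 alkene by the peroxomolybdenum reagent, and loss of the polar product on desilylation. Fallback, from 29 back to 36, with the N–O bond made before the alkene is present: m-chloroperbenzoic acid oxidises the ring nitrogen of 29 to 3-bromo-5-[(1R,2S,5R,6S)-2,5-bis(triethylsilyloxy)-7-oxabicyclo[4.1.0]heptan-2-yl]-2,4-bis[2-(trimethylsilyl)ethoxy]pyridine 1-oxide F8. Bromine–magnesium exchange with i-PrMgCl·LiCl (known for halopyridine N-oxides) and addition to 14 gives the carbinol N-oxide F9. Dess–Martin oxidation gives the ketone N-oxide F10. Bu4NF then removes all four silicon-based groups, and the 2-oxidopyridine N-oxide that is released is the 1-hydroxy-2-pyridone 36.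

**Further compounds**

F1 | step 5 | (6E)-8-(trimethylsilyl)oct-6-enal | O=CCCCC/C=C/C[Si](C)(C)C
F2 | step 5 | (1R,2S,5R)-menthyl 2-acetyl-10-(trimethylsilyl)deca-2,8-dienoate | CC(=O)C(=CCCCC/C=C/C[Si](C)(C)C)C(=O)O[C@@H]1C[C@H](C)CC[C@H]1C(C)C
F3 | step 5 | (1R,2S,5R)-menthyl 2-(2-ethenylcyclohexyl)-3-oxobutanoate | CC(=O)C(C(=O)O[C@@H]1C[C@H](C)CC[C@H]1C(C)C)[C@@H]1CCCCC1C=C
F4 | step 5 | (1R,2S,5R)-menthyl (8aS)-2-hydroxy-2-methyl-1,2,3,5,6,7,8,8a-octahydronaphthalene-1-carboxylate | CC1(O)CC=C2CCCC[C@H]2C1C(=O)O[C@@H]1C[C@H](C)CC[C@H]1C(C)C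
F5 | step 6 | (1R,2S,5R)-menthyl (2E)-nona-2,8-dienoate | C=CCCCC/C=C/C(=O)O[C@@H]1C[C@H](C)CC[C@H]1C(C)C
F6 | step 6 | (1R,2S,5R)-menthyl (2E)-8-oxooct-2-enoate | O=CCCCC/C=C/C(=O)O[C@@H]1C[C@H](C)CC[C@H]1C(C)C
F7 | step 6 | (1R,2S,5R)-menthyl (2E,8E,10E)-dodeca-2,8,10-trienoate | C/C=C/C=C/CCCC/C=C/C(=O)O[C@@H]1C[C@H](C)CC[C@H]1C(C)C
F8 | step 23 | 3-bromo-5-[(1R,2S,5R,6S)-2,5-bis(triethylsilyloxy)-7-oxabicyclo[4.1.0]heptan-2-yl]-2,4-bis[2-(trimethylsilyl)ethoxy]pyridine 1-oxide | C[Si](C)(C)CCOc1[n+]([O-])cc(c(OCC[Si](C)(C)C)c1Br)[C@@]1(O[Si](CC)(CC)CC)CC[C@@H](O[Si](CC)(CC)CC)[C@H]2O[C@H]21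
F9 | step 23 | carbinol N-oxide: the 1-oxide of 31 | C[C@H]1C=C[C@H]2CCCC[C@H]2[C@@H]1C(O)c1c(OCC[Si](C)(C)C)c([C@@]2(O[Si](CC)(CC)CC)CC[C@@H](O[Si](CC)(CC)CC)[C@H]3O[C@H]32)c[n+]([O-])c1OCC[Si](C)(C)C
F10 | step 23 | ketone N-oxide: the 1-oxide of 32 | C[C@H]1C=C[C@H]2CCCC[C@H]2[C@@H]1C(=O)c1c(OCC[Si](C)(C)C)c([C@@]2(O[Si](CC)(CC)CC)CC[C@@H](O[Si](CC)(CC)CC)[C@H]3O[C@H]32)c[n+]([O-])c1OCC[Si](C)(C)C
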